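**Strategy.** Everything rests on reading ring B (C8–C13: enone carbonyl C13, tetrasubstituted C8=C9, carbinol C10 para to C13) as a benzene in disguise, fused through C8=C9 to carbocycle C (C3, C9, C8, C7, C6, C14). A rhodium-catalysed [2+2+2] cyclotrimerisation of an open-chain (R)-1,7-diyne with acetylene makes C8–C9, C10–C11 and C12–C13 at once and delivers both rings as a 5-ethoxy-2-tetralone. The diyne is a quaternary α-ethynyl β-keto ester whose ketone chain ends in an ethoxyalkyne; its stereocentre becomes C3. After the key step the ketone becomes C14, the quaternary ester the lactam, the propanoate ring A, and phenol dearomatisation restores C10–OH and the enone.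

Key step: step 6

Labels: carbons are counted along the target SMILES after the ester carbon: C1 (CH–CO2Me), C2, C3 (quaternary), C4 (lactam C=O), N, C5, C6, C7, C8=C9, C10 (C–OH), C11, C12, C13 (enone C=O), C14 (quaternary, bears C15H2OAc), C16, C17, C18 (ketone), C19 (CH–CH3), C20. Ring A = C1, C2, C3, C9, C10; ring B = C8–C13; ring C = C3, C9, C8, C7, C6, C14; ring D = lactam (C3, C4, N, C5, C6, C14); ring E = nine-membered ring. "Upper face" of the ring A/ring B plane is the face of the C14 bridge, "lower face" that of the lactam bridge C4–N–C5. In the target the C1 ester is on the upper face and the C10 hydroxyl on the lower face.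

Remark on the structures: (R)-8 and (R)-10 have the same spatial arrangement at the quaternary carbon, and it is the one needed at C3, so no structure needs correcting.

Assumption: C19 is α to a ketone only from step 19 onwards, and the later steps are chosen not to enolise that ketone, so its configuration is taken from amine 20.

Step 1
Reactants: 1 ethoxyacetylene; 2 oxetane
Product: 3 5-ethoxypent-4-yn-1-ol
Conditions: n-BuLi, THF, −78 °C; BF3·OEt2, then 2, −78 °C; NaHCO3 (aq.) quench
Reagents that add atoms: none
Why: BF3-assisted SN2 opening of oxetane by the lithium alkoxyacetylide is a standard route to 4-alkyn-1-ols and keeps the acid-labile ynol ether cold and then basic; the acetylide is used as the nucleophile because a 3-alkoxypropargylic halide would ionise to an alkoxyallenyl cation and is not a usable electrophile.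

Step 2
Reactants: 3 5-ethoxypent-4-yn-1-ol
Product: 4 5-ethoxypent-4-ynal
Conditions: (n-Pr4N)RuO4 (5 mol %), N-methylmorpholine N-oxide, 4 Å molecular sieves, CH2Cl2, 0 °C → rt
Reagents that add atoms: none
Why: Ley–Griffith oxidation is neutral, stops at the aldehyde and offers no electrophile or acid to the ynol ether.

Step 3
Reactants: 4 5-ethoxypent-4-ynal; 5 dimethyl glutarate
Product: 6 dimethyl 2-(5-ethoxy-1-hydroxypent-4-yn-1-yl)pentanedioate (diastereomer mixture)
Conditions: LiN(i-Pr)2 (1.05 equiv), THF, −78 °C; then 4, −78 °C; NH4Cl (aq.) at −78 °C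
Reagents that add atoms: none
Why: Directed aldol addition of the lithium mono-enolate of the diester to the aldehyde, quenched cold before the aldolate can lactonise; no stereocontrol is needed because both new centres are erased in steps 4 and 5.

Step 4
Reactants: 6 dimethyl 2-(5-ethoxy-1-hydroxypent-4-yn-1-yl)pentanedioate
Product: 7 dimethyl 2-(5-ethoxypent-4-ynoyl)pentanedioate
Conditions: Dess–Martin periodinane, pyridine, CH2Cl2, 0 °C → rt
Reagents that add atoms: none
Why: Dess–Martin oxidation of a β-hydroxy ester to the β-keto ester, with pyridine buffering the acetic acid that would otherwise hydrate the ynol ether.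

Step 5
Reactants: 7 dimethyl 2-(5-ethoxypent-4-ynoyl)pentanedioate
Product: 8 methyl (2R)-7-ethoxy-2-ethynyl-2-(3-methoxy-3-oxopropyl)-3-oxohept-6-ynoate
Conditions: TMS-EBX (1.2 equiv), KF, chiral N-spiro binaphthyl-derived quaternary ammonium bromide (5 mol %), toluene, −40 °C
Reagents that add atoms: 1-[(trimethylsilyl)ethynyl]-1,2-benziodoxol-3(1H)-one (TMS-EBX), C[Si](C)(C)C#CI1OC(=O)c2ccccc12
Why: Electrophilic α-ethynylation of the β-keto ester enolate by the ethynyl benziodoxolone (addition to the iodine-bound alkyne, α-elimination, 1,2-hydride shift) under chiral ion-pair (phase-transfer) catalysis, in which the ammonium cation shields one enolate face and sets the (R) quaternary centre; the catalyst antipode is chosen accordingly and any minor enantiomer is removed as a diastereomer after step 14.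

Step 6
Reactants: 8 methyl (2R)-7-ethoxy-2-ethynyl-2-(3-methoxy-3-oxopropyl)-3-oxohept-6-ynoate; 9 acetylene
Product: 10 methyl (1R)-5-ethoxy-1-(3-methoxy-3-oxopropyl)-2-oxo-3,4-dihydro-2H-naphthalene-1-carboxylate
Conditions: RhCl(PPh3)3 (5 mol %), C2H2 (1 atm), toluene, 25 → 50 °C, 8 added slowly
Reagents that add atoms: none
Why: RhCl(PPh3)3 loses phosphine, binds both alkynes of the 1,7-diyne and couples them oxidatively (monovalent to trivalent rhodium) to a rhodacyclopentadiene, which makes C8–C9 and with it carbocycle C; acetylene then inserts and reductive elimination forms C10–C11 and C12–C13 and releases benzene ring B. The closest known reaction type is the rhodium-catalysed [2+2+2] cyclotrimerisation of tethered diynes with acetylene, which tolerates ketones, esters and heteroatom-substituted alkynes such as ynamides and alkynyl ethers. Ring C closes by oxidative cyclisation of the tethered diyne on the metal (a six-membered ring fused to the metallacycle, helped by the gem-disubstituted C3), and ring B closes by alkyne insertion into the rhodacycle followed by C–C reductive elimination. No stereocentre is formed, and C3, which has no hydrogen and is not one of the reacting carbons, keeps its (R) configuration. The step needs cross-selectivity over diyne homo-oligomerisation, which the tether, slow addition of 8 into acetylene-saturated solvent and the reluctance of this catalyst to trimerise acetylene alone should secure; symmetric acetylene leaves no regiochemical question, and the neutral aprotic medium keeps the ynol ether intact so that the ethoxy group ends up on C13.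

Step 7
Reactants: 10 ethoxy tetralone
Product: 11 methyl (1R)-5-hydroxy-1-(3-methoxy-3-oxopropyl)-2-oxo-3,4-dihydro-2H-naphthalene-1-carboxylate
Conditions: BCl3, n-Bu4NI, CH2Cl2, −78 → 0 °C
Reagents that add atoms: none
Why: Lewis-acid-assisted SN2 dealkylation of the aryl ethyl ether by iodide is done here, while only two esters and a ketone are present, so that the phenol can carry a benzyl group that later comes off without acid or base.

Step 8
Reactants: 11 hydroxy tetralone
Product: 12 methyl (1R)-8-bromo-5-hydroxy-1-(3-methoxy-3-oxopropyl)-2-oxo-3,4-dihydro-2H-naphthalene-1-carboxylate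
Conditions: NBS (1.0 equiv), MeCN, −20 → 0 °C
Reagents that add atoms: N-bromosuccinimide, O=C1CCC(=O)N1Br
Why: Electrophilic aromatic bromination of a phenol goes para to the hydroxyl, which is C10 (C8 of the tetralone), and one equivalent at low temperature should avoid ortho bromination and ketone α-bromination.

Step 9
Reactants: 12 bromo hydroxy tetralone
Product: 13 methyl (1R)-5-(benzyloxy)-8-bromo-1-(3-methoxy-3-oxopropyl)-2-oxo-3,4-dihydro-2H-naphthalene-1-carboxylate
Conditions: BnBr, K2CO3, acetone, rt
Reagents that add atoms: benzyl bromide, BrCc1ccccc1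
Why: Williamson etherification of the phenoxide; carbonate is too weak to enolise the ketone or to start retro-Claisen cleavage of the quaternary β-keto ester.

Step 10
Reactants: 14 (4S)-4-benzyl-3-propanoyl-1,3-oxazolidin-2-one; 15 acrolein
Product: 16 (4S)-4-benzyl-3-[(2S,3R)-3-hydroxy-2-methylpent-4-enoyl]-1,3-oxazolidin-2-one
Conditions: n-Bu2BOTf, i-Pr2NEt, CH2Cl2, −78 → 0 °C; then 15, −78 °C; H2O2, MeOH, pH 7 buffer
Reagents that add atoms: none
Why: Boron-mediated syn-aldol of the (Z)-enolate of an N-acyl oxazolidinone through a chair transition state, in which the benzyl group of the auxiliary fixes the (2S) methyl centre (the future C19) and the syn (3R) carbinol, which is only a temporary centre.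

Step 11
Reactants: 16 aldol adduct
Product: 17 (4S)-4-benzyl-3-[(2S,3R)-3-(tert-butyldimethylsilyloxy)-2-methylpent-4-enoyl]-1,3-oxazolidin-2-one
Conditions: TBSOTf, 2,6-lutidine, CH2Cl2, 0 °C
Reagents that add atoms: tert-butyldimethylsilyl trifluoromethanesulfonate, CC(C)(C)[Si](C)(C)OS(=O)(=O)C(F)(F)F
Why: Silylation of the secondary allylic alcohol gives an ether that should survive amide bases, ylide and palladium and is removed by dilute acid in step 18.

Step 12
Reactants: 17 silyl ether
Product: 18 (2R,3R)-3-(tert-butyldimethylsilyloxy)-2-methylpent-4-en-1-ol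
Conditions: LiBH4, MeOH (1 equiv), THF, 0 °C
Reagents that add atoms: none
Why: Reductive cleavage of the N-acyl oxazolidinone by borohydride gives the primary alcohol without touching the α-centre and returns the auxiliary.

Step 13
Reactants: 18 (2R,3R)-3-(tert-butyldimethylsilyloxy)-2-methylpent-4-en-1-ol
Product: 20 (2R,3R)-3-(tert-butyldimethylsilyloxy)-2-methylpent-4-en-1-amine, via azide 19 (not isolated)
Conditions: PPh3, DIAD, (PhO)2P(O)N3, THF, 0 °C → rt; then PPh3, H2O, 50 °C
Reagents that add atoms: diphenylphosphoryl azide, [N-]=[N+]=NP(=O)(Oc1ccccc1)Oc1ccccc1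
Why: Mitsunobu azidation of the primary alcohol followed in the same flask by Staudinger reduction gives the primary amine; neither stereocentre is involved.

Step 14
Reactants: 13 benzyloxy bromo tetralone; 20 amine
Product: 22 bromo keto-lactam, via Mannich base 21 (not isolated)
Conditions: 20 (1.1 equiv), (CH2O)n, AcOH (1.0 equiv), EtOH, 70 °C; then toluene, 110 °C
Reagents that add atoms: formaldehyde (as paraformaldehyde), C=O
Why: Mannich aminomethylation at the only enolisable position (C6) followed by intramolecular aminolysis of the quaternary methyl ester closes lactam ring D; only the C6 epimer with the aminomethyl group cis to the ester can cyclise and the other equilibrates through the enol, so C6 follows from C3, and the lactam derived from any (S)-8 is a diastereomer that is separated here.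

Step 15
Reactants: 22 bromo keto-lactam
Product: 23 bromo enol ether lactam (C14=CH–OMe, E/Z mixture)
Conditions: Ph3P(CH2OMe)Cl, KN(SiMe3)2, THF, 0 °C; then 22, 0 °C → rt
Reagents that add atoms: (methoxymethyl)triphenylphosphonium chloride, COC[P+](c1ccccc1)(c1ccccc1)c1ccccc1.[Cl-]
Why: Wittig methoxymethylenation of the bridging C14 ketone, which cannot enolise (C3 quaternary, C6 bridgehead), installs C15 as a masked aldehyde and removes the retro-Claisen-prone β-keto amide before strong base is used; the enol ether geometry is irrelevant.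

Step 16
Reactants: 23 bromo enol ether lactam
Product: 24 indane ester (ring A closed, C1 epimer mixture)
Conditions: Pd2(dba)3 (5 mol %), P(t-Bu)3 (12 mol %), LiN(SiMe3)2 (2.2 equiv), toluene, rt → 60 °C
Reagents that add atoms: none
Why: Palladium-catalysed intramolecular α-arylation of the ester enolate (oxidative addition of zerovalent palladium into C10–Br, enolate binding, reductive elimination from a six-membered palladacycle) closes ring A; the ester is now the only enolisable site, and the C1 mixture is erased in step 17.

Step 17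
Reactants: 24 indane ester
Product: 27 indene ester (C1=C2), via selenide 25 (not isolated), via selenoxide 26 (not isolated)
Conditions: LiN(i-Pr)2, THF, −78 °C; PhSeBr; then m-CPBA (1.0 equiv), CH2Cl2, −78 °C; i-Pr2NH, −78 °C → rt
Reagents that add atoms: none
Why: Enolate selenenylation and selenoxide syn-elimination, which can only take a C2 hydrogen, give the conjugated indene ester; cold peracid oxidises selenium faster than the enol ether and the amine traps the selenenic acid.

Step 18
Reactants: 27 indene ester
Product: 29 hydroxy aldehyde, via silyl ether aldehyde 28 (not isolated)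
Conditions: HCl (2 M aq.), THF, rt
Reagents that add atoms: water, O
Why: Acid hydrolysis of the enol ether to the C14 aldehyde and cleavage of the silyl ether in one operation; the configuration at C14 is left open because it becomes an enolate in step 20.

Step 19
Reactants: 29 hydroxy aldehyde
Product: 30 vinyl ketone aldehyde
Conditions: Dess–Martin periodinane, NaHCO3, CH2Cl2, 0 °C
Reagents that add atoms: none
Why: Dess–Martin oxidation of the allylic alcohol to the vinyl ketone under buffered, non-enolising conditions that leave the aldehyde and C19 untouched; the product is used at once.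

Step 20
Reactants: 30 vinyl ketone aldehyde
Product: 31 pentacyclic aldehyde
Conditions: DBU (0.3 equiv), MeCN, 0 °C, 0.005 M
Reagents that add atoms: none
Why: Intramolecular Michael addition of the α-branched aldehyde enolate to the vinyl ketone forms C14–C16, the quaternary centre and nine-membered ring E; because the tether runs from N, C16 must enter on the ring D side of C14 and the formyl group is left over ring C, and the catalytic amidine enolises the aldehyde far faster than the C18 ketone, so C19 should be kept.

Step 21
Reactants: 31 pentacyclic aldehyde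
Product: 32 pentacyclic alcohol (C15H2OH)
Conditions: NaBH4, EtOH/CH2Cl2, −78 °C
Reagents that add atoms: none
Why: Chemoselective borohydride reduction of an aldehyde in the presence of a dialkyl ketone at low temperature; the conjugated ester and the lactam do not react.

Step 22
Reactants: 32 pentacyclic alcohol
Product: 33 pentacyclic acetate
Conditions: Ac2O, pyridine, DMAP (cat.), CH2Cl2, 0 °C → rt
Reagents that add atoms: acetic anhydride, CC(=O)OC(C)=O
Why: Acylation of the primary alcohol before the phenol is freed, so that no selective acetylation is needed later and no internal hydroxyl can trap the dearomatisation intermediate.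

Step 23
Reactants: 33 pentacyclic acetate
Product: 34 phenol (C1=C2 saturated, benzyl removed)
Conditions: H2 (1 atm), Pd/C (10 %), EtOAc, rt
Reagents that add atoms: none
Why: Heterogeneous hydrogenation saturates the indene C1=C2 bond and hydrogenolyses the benzyl ether in one step; hydrogen should arrive on the lower face because the upper face is blocked by the C14 bridge and its acetoxymethyl group, which places the C1 ester on the upper face as in the target.

Step 24
Reactants: 34 phenol
Product: 35 para-quinol dienone
Conditions: PhI(OAc)2, MeCN/H2O (4:1), 0 °C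
Reagents that add atoms: water, O
Why: Oxidative dearomatisation of a para-alkyl phenol by a trivalent iodine reagent, with water adding to the para carbon C10; water should enter on the lower face, anti to the adjacent C1 ester and to the acetoxymethyl group, which sets C10.

Step 25
Reactants: 35 para-quinol dienone
Product: 36 CNP0211170.1 (target)
Conditions: H2 (1 atm), RhCl(PPh3)3 (10 mol %), toluene/EtOH (1:1), rt
Reagents that add atoms: none
Why: Homogeneous hydrogenation with RhCl(PPh3)3 reduces the disubstituted C11=C12 bond of the cross-conjugated dienone and leaves the tetrasubstituted C8=C9 enone, the tertiary allylic alcohol and the other carbonyl groups intact.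

**Compound list**

1 | ethoxyacetylene | CCOC#C | starting material
2 | oxetane | C1COC1 | starting material
3 | 5-ethoxypent-4-yn-1-ol | CCOC#CCCCO | intermediate
4 | 5-ethoxypent-4-ynal | CCOC#CCCC=O | intermediate
5 | dimethyl glutarate | COC(=O)CCCC(=O)OC | starting material
6 | dimethyl 2-(5-ethoxy-1-hydroxypent-4-yn-1-yl)pentanedioate (diastereomer mixture) | COC(=O)CCC(C(=O)OC)C(O)CCC#COCC | intermediate
7 | dimethyl 2-(5-ethoxypent-4-ynoyl)pentanedioate | COC(=O)CCC(C(=O)OC)C(=O)CCC#COCC | intermediate
8 | methyl (2R)-7-ethoxy-2-ethynyl-2-(3-methoxy-3-oxopropyl)-3-oxohept-6-ynoate | COC(=O)CC[C@](C#C)(C(=O)OC)C(=O)CCC#COCC | intermediate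
9 | acetylene | C#C | starting material
10 | methyl (1R)-5-ethoxy-1-(3-methoxy-3-oxopropyl)-2-oxo-3,4-dihydro-2H-naphthalene-1-carboxylate | COC(=O)CC[C@@]1(C(=O)OC)c2cccc(OCC)c2CCC1=O | intermediate
11 | methyl (1R)-5-hydroxy-1-(3-methoxy-3-oxopropyl)-2-oxo-3,4-dihydro-2H-naphthalene-1-carboxylate | COC(=O)CC[C@@]1(C(=O)OC)c2cccc(O)c2CCC1=O | intermediate
12 | methyl (1R)-8-bromo-5-hydroxy-1-(3-methoxy-3-oxopropyl)-2-oxo-3,4-dihydro-2H-naphthalene-1-carboxylate | COC(=O)CC[C@@]1(C(=O)OC)c2c(Br)ccc(O)c2CCC1=O | intermediate
13 | methyl (1R)-5-(benzyloxy)-8-bromo-1-(3-methoxy-3-oxopropyl)-2-oxo-3,4-dihydro-2H-naphthalene-1-carboxylate | COC(=O)CC[C@@]1(C(=O)OC)c2c(Br)ccc(OCc3ccccc3)c2CCC1=O | intermediate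
14 | (4S)-4-benzyl-3-propanoyl-1,3-oxazolidin-2-one | O=C1OC[C@H](Cc2ccccc2)N1C(=O)CC | starting material
15 | acrolein | C=CC=O | starting material
16 | (4S)-4-benzyl-3-[(2S,3R)-3-hydroxy-2-methylpent-4-enoyl]-1,3-oxazolidin-2-one | O=C1OC[C@H](Cc2ccccc2)N1C(=O)[C@@H](C)[C@H](O)C=C | intermediate
17 | (4S)-4-benzyl-3-[(2S,3R)-3-(tert-butyldimethylsilyloxy)-2-methylpent-4-enoyl]-1,3-oxazolidin-2-one | O=C1OC[C@H](Cc2ccccc2)N1C(=O)[C@@H](C)[C@H](O[Si](C)(C)C(C)(C)C)C=C | intermediate
18 | (2R,3R)-3-(tert-butyldimethylsilyloxy)-2-methylpent-4-en-1-ol | OC[C@@H](C)[C@H](O[Si](C)(C)C(C)(C)C)C=C | intermediate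
19 | tert-butyl{[(3R,4R)-5-azido-4-methylpent-1-en-3-yl]oxy}dimethylsilane | [N-]=[N+]=NC[C@@H](C)[C@H](O[Si](C)(C)C(C)(C)C)C=C | intermediate (not isolated)
20 | (2R,3R)-3-(tert-butyldimethylsilyloxy)-2-methylpent-4-en-1-amine | NC[C@@H](C)[C@H](O[Si](C)(C)C(C)(C)C)C=C | intermediate
21 | Mannich base: 13 carrying CH2NH–[(2R,3R)-3-(tert-butyldimethylsilyloxy)-2-methylpent-4-enyl] on C6 (tetralone C3, both epimers) | COC(=O)CC[C@@]1(C(=O)OC)c2c(Br)ccc(OCc3ccccc3)c2CC(CNC[C@@H](C)[C@H](O[Si](C)(C)C(C)(C)C)C=C)C1=O | intermediate (not isolated)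
22 | bromo keto-lactam: rings B, C, D; C3 and C6 bridged by C4(=O)–N–C5H2 and by the C14 ketone; N carries the (2R,3R)-3-(tert-butyldimethylsilyloxy)-2-methylpent-4-enyl chain; C3 carries CH2CH2CO2Me; C10–Br; C13–OBn | COC(=O)CC[C@@]12C(=O)N(C[C@@H](C)[C@H](O[Si](C)(C)C(C)(C)C)C=C)C[C@@H](Cc3c(OCc4ccccc4)ccc(Br)c31)C2=O | intermediate
23 | bromo enol ether lactam: as 22 with C14=CH–OMe (E/Z mixture) in place of the ketone | COC(=O)CC[C@@]12C(=O)N(C[C@@H](C)[C@H](O[Si](C)(C)C(C)(C)C)C=C)C[C@@H](Cc3c(OCc4ccccc4)ccc(Br)c31)C2=COC | intermediate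
24 | indane ester: as 23 with ring A closed by a C1–C10 bond in place of bromine (C1 epimers) | COC(=O)C1C[C@@]23C(=O)N(C[C@@H](C)[C@H](O[Si](C)(C)C(C)(C)C)C=C)C[C@@H](Cc4c(OCc5ccccc5)ccc1c42)C3=COC | intermediate
25 | selenide: as 24 with phenylselanyl on C1 | COC(=O)C1([Se]c6ccccc6)C[C@@]23C(=O)N(C[C@@H](C)[C@H](O[Si](C)(C)C(C)(C)C)C=C)C[C@@H](Cc4c(OCc5ccccc5)ccc1c42)C3=COC | intermediate (not isolated)
26 | selenoxide of 25 | COC(=O)C1([Se](=O)c6ccccc6)C[C@@]23C(=O)N(C[C@@H](C)[C@H](O[Si](C)(C)C(C)(C)C)C=C)C[C@@H](Cc4c(OCc5ccccc5)ccc1c42)C3=COC | intermediate (not isolated)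
27 | indene ester: as 24 with a C1=C2 double bond | COC(=O)C1=C[C@@]23C(=O)N(C[C@@H](C)[C@H](O[Si](C)(C)C(C)(C)C)C=C)C[C@@H](Cc4c(OCc5ccccc5)ccc1c42)C3=COC | intermediate
28 | silyl ether aldehyde: as 27 with C14H–CHO in place of the enol ether (C14 epimers) | COC(=O)C1=C[C@@]23C(=O)N(C[C@@H](C)[C@H](O[Si](C)(C)C(C)(C)C)C=C)C[C@@H](Cc4c(OCc5ccccc5)ccc1c42)C3C=O | intermediate (not isolated)
29 | hydroxy aldehyde: as 28 with the free (3R) allylic alcohol | COC(=O)C1=C[C@@]23C(=O)N(C[C@@H](C)[C@H](O)C=C)C[C@@H](Cc4c(OCc5ccccc5)ccc1c42)C3C=O | intermediate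
30 | vinyl ketone aldehyde: as 29 with the N-chain oxidised to (2R)-2-methyl-3-oxopent-4-enyl | COC(=O)C1=C[C@@]23C(=O)N(C[C@@H](C)C(=O)C=C)C[C@@H](Cc4c(OCc5ccccc5)ccc1c42)C3C=O | intermediate
31 | pentacyclic aldehyde: ring E closed by C14–C16; C14 quaternary with CHO over ring C; C18 ketone; (R)-C19 methyl; C1=C2; C13–OBn | COC(=O)C1=C[C@@]23C(=O)N4C[C@@H](Cc5c(OCc6ccccc6)ccc1c52)[C@]3(C=O)CCC(=O)[C@H](C)C4 | intermediate
32 | pentacyclic alcohol: as 31 with C15H2OH | COC(=O)C1=C[C@@]23C(=O)N4C[C@@H](Cc5c(OCc6ccccc6)ccc1c52)[C@]3(CO)CCC(=O)[C@H](C)C4 | intermediate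
33 | pentacyclic acetate: as 32 with C15H2OAc | COC(=O)C1=C[C@@]23C(=O)N4C[C@@H](Cc5c(OCc6ccccc6)ccc1c52)[C@]3(COC(C)=O)CCC(=O)[C@H](C)C4 | intermediate
34 | phenol: as 33 with C1–C2 saturated (C1–H lower face, CO2Me upper face) and free C13–OH | COC(=O)[C@@H]1C[C@@]23C(=O)N4C[C@@H](Cc5c(O)ccc1c52)[C@]3(COC(C)=O)CCC(=O)[C@H](C)C4 | intermediate
35 | para-quinol dienone: the target with an extra C11=C12 double bond (C10–OH lower face) | COC(=O)[C@@H]1C[C@@]23C(=O)N4C[C@@H](CC5=C2[C@]1(O)C=CC5=O)[C@]3(COC(C)=O)CCC(=O)[C@H](C)C4 | intermediate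
36 | CNP0211170.1 | COC(=O)[C@@H]1C[C@@]23C(=O)N4C[C@@H](CC5=C2[C@]1(O)CCC5=O)[C@]3(COC(C)=O)CCC(=O)[C@H](C)C4 | target

**Totals.** Total step count: 25. Longest linear sequence: 21 steps (steps 1–9 and 14–25, from ethoxyacetylene 1); the amine branch (steps 10–13) joins at step 14.

**Steps most likely to fail**

Step 6. Process at risk: the first alkyne–alkyne coupling on rhodium may be outrun by intermolecular oligomerisation of the diyne or by dimerisation at its terminal alkyne, because the concentration of dissolved acetylene is low and hard to control. Fallback (sets out from 8, returns at 10): the gas is replaced by a liquid monoalkyne in large excess, (trimethylsilyl)acetylene, with RhCl(PPh3)3 in toluene at 40 °C. This should give the 6-silyl tetralone, methyl (1R)-5-ethoxy-1-(3-methoxy-3-oxopropyl)-2-oxo-6-(trimethylsilyl)-3,4-dihydro-2H-naphthalene-1-carboxylate F1, together with its 7-silyl regioisomer, methyl (1R)-5-ethoxy-1-(3-methoxy-3-oxopropyl)-2-oxo-7-(trimethylsilyl)-3,4-dihydro-2H-naphthalene-1-carboxylate F2. Both converge on 10 by ipso-protodesilylation with CF3CO2H in CH2Cl2.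

Step 20. Process at risk: the nine-membered ring may close too slowly, so that the aldehyde enolate is diverted into intermolecular Michael or aldol reactions, or C19 epimerises under base. Fallback (sets out from 27, returns at 31): the nucleophile is changed from an enolate to the neutral enol ether. The silyl ether of 27 is removed with n-Bu4NF/AcOH in THF to give the allylic alcohol enol ether F3. Oxidation with Dess–Martin periodinane/NaHCO3 gives the vinyl ketone enol ether F4. BF3·OEt2 in CH2Cl2 at −78 °C then activates the enone for attack by the tethered methyl enol ether (Mukaiyama–Michael type, no base), and aqueous NaHCO3 hydrolyses the resulting oxocarbenium ion to aldehyde 31.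

Step 24. Process at risk: loss of the acidic C1 proton from the oxidised phenol (quinone methide formation), attack at an ortho carbon, or poor facial selectivity of water addition. Fallback (sets out from 34, returns at 35): dearomatisation by singlet oxygen in place of the iodine reagent. KHSO5 (as 2KHSO5·KHSO4·K2SO4) and NaHCO3 in MeCN/H2O generate singlet oxygen, which should add to the phenol at C10 anti to the C1 ester and give the para-hydroperoxy dienone F5. Reduction of the O–O bond with Me2S then gives 35.

Further compounds
F1 | step 6 | methyl (1R)-5-ethoxy-1-(3-methoxy-3-oxopropyl)-2-oxo-6-(trimethylsilyl)-3,4-dihydro-2H-naphthalene-1-carboxylate | COC(=O)CC[C@@]1(C(=O)OC)c2ccc([Si](C)(C)C)c(OCC)c2CCC1=O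
F2 | step 6 | methyl (1R)-5-ethoxy-1-(3-methoxy-3-oxopropyl)-2-oxo-7-(trimethylsilyl)-3,4-dihydro-2H-naphthalene-1-carboxylate | COC(=O)CC[C@@]1(C(=O)OC)c2cc([Si](C)(C)C)cc(OCC)c2CCC1=O
F3 | step 20 | allylic alcohol enol ether: 27 without the silyl group | COC(=O)C1=C[C@@]23C(=O)N(C[C@@H](C)[C@H](O)C=C)C[C@@H](Cc4c(OCc5ccccc5)ccc1c42)C3=COC
F4 | step 20 | vinyl ketone enol ether: F3 with the N-chain oxidised to (2R)-2-methyl-3-oxopent-4-enyl | COC(=O)C1=C[C@@]23C(=O)N(C[C@@H](C)C(=O)C=C)C[C@@H](Cc4c(OCc5ccccc5)ccc1c42)C3=COC
F5 | step 24 | para-hydroperoxy dienone: 35 with C10–OOH in place of C10–OH | COC(=O)[C@@H]1C[C@@]23C(=O)N4C[C@@H](CC5=C2[C@]1(OO)C=CC5=O)[C@]3(COC(C)=O)CCC(=O)[C@H](C)C4
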